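As the chemist following the north-west flask, where a single-handed free catalyst joined partner to both mirror-image substrates while a racemization catalyst turned each substrate into the other, I had its first readings and an earlier north run with a different charge of racemization catalyst.

in all of them: left-handed substrate 14 mM; right-handed substrate 14 mM; partner 30.8 mM; free catalyst 20 µM
- north-west: racemization catalyst 70 µM; the very flask that is asked about, followed so far
- north: racemization catalyst 100 µM; run made earlier
- flask: racemization catalyst 70 µM; time 50 min

1. left-handed product and right-handed product together, in percent of the left-handed substrate and right-handed substrate charged together, at 50 min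
2. excess of left-handed product over right-handed product in the product at 50 min
3. whether the exchange between left-handed substrate and right-handed substrate keeps pace with the reaction: how far the product's excess at 50 min gets from its value without exchange to its value with instant exchange (above 80% keeps pace, below 20% hardly takes part, else lags behind)

- free catalyst is single-handed; left-handed substrate and right-handed substrate are mirror images of each other, charged as a racemate, each of them at the stated concentration
- an excess is below zero if the other one leads

| run | time / min | left-handed product / % | right-handed product / % | left-handed substrate / % |
|---|---|---|---|---|
| north-west | 0.833 | 5.7 | 2.8 | 46.4 |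
| north-west | 1.33 | 4.4 | 4.4 | 45.5 |
| north-west | 2.00 | 8.0 | 6.3 | 44.1 |
| north-west | 4.00 | 12.9 | 9.4 | 34.9 |
| north-west | 6.00 | 19.4 | 12.0 | 32.5 |
| north-west | 10.0 | 25.4 | 16.6 | 27.5 |
| north | 3.00 | 11.8 | 7.0 | 37.0 |
| north | 10.0 | 25.1 | 14.6 | 28.1 |
| north | 20.0 | 33.2 | 22.3 | 23.2 |
| north | 25.0 | 36.1 | 25.0 | 18.9 |
| north | 40.0 | 41.5 | 27.5 | 15.7 |
| north | 50.0 | 46.2 | 30.9 | 13.2 |

(each reading ± 1 percentage point)

I read these tables in logarithms, where the logarithm of the ratio of the momentary rates of forming left-handed and right-handed product is the logarithm of the selectivity factor s, the ratio of the two rate constants, plus the logarithm of [left-handed substrate]/[right-handed substrate]. Both tables have a row at 10.0 min, and the ratio of their pooled products, summed since the start and with the second term left out, gave the reading s = 1.62, or 0.209 in powers of ten, with the scatter of the readings in it. With instant exchange the second term vanishes, so the product's excess is s less one over s plus one, a ceiling of 23.6%.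

I then went to the last north row, at 50.0 min, where the products summed to 77.1% and their excess read 19.8%, lower than the ceiling. Without exchange the logarithms of the two fractions left stand in the ratio s, and setting their mean to the logarithm of the unreacted 22.9% gave a floor of 10.7%. The north reading therefore stood 70.7% of the way up, between 20% and 80%. Although the flask held less racemization catalyst than north, I committed to those same values for it, and to the verdict that exchange lags behind.

The forecast, which set the selectivity at 1.8 against my 1.62 on the ground that “Early product ratios of about 1.7–1.8 suggest a selectivity near 1.8”, gave 75% (71% to 79%), 18.5% (15% to 22%) and lags behind, its first two lower than mine .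

The flask gave 73.9%, 3.2 percentage points under my reading, with an excess of 20.9%, 71% of the way, so exchange lags behind.

    left-handed substrate + racemization catalyst ⇌ right-handed substrate + racemization catalyst, rate k1*[racemization catalyst]*[left-handed substrate] forward; the back reaction follows from the equilibrium constant (k = 26.9 L mol⁻¹ s⁻¹)
    2 partner → homo dimer (k = 0.0259 L mol⁻¹ s⁻¹)
    partner + free catalyst + left-handed substrate → free catalyst + left-handed product (k = 5870 L² mol⁻² s⁻¹)
    partner + free catalyst + right-handed substrate → free catalyst + right-handed product (k = 3560 L² mol⁻² s⁻¹)
    partner ⇌ dormant form (K = 1.40, k = 0.0263 s⁻¹)
    2 racemization catalyst → spent catalyst (k = 2.90 L mol⁻¹ s⁻¹)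

Left-handed substrate had an exchange half-life of 6.1 min, forward step alone and at the racemization catalyst's charge, shorter than the 23 min of right-handed substrate by its reaction with partner at 8.28 min, yet half of that reaction's turnover up to 50 min was done by 8.46 min, and at 5.00 min the flask held 34.8% left-handed against 38.1% right-handed substrate. The flask's excess ended 2.7 points under my ceiling of 23.6%, while the neighbouring flask with free catalyst at 0.0050 mM reached 40.0% product with an excess of 23.2%, 0.40 points under that ceiling.

The earlier runs and the new flask are simulated for an exercise; the scatter is artificial.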